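Start from the summer run: its target curve bends early, and that bend is what to carry to the next flask.

| setting | summer | midnight | winter | flask |
|---|---|---|---|---|
| substrate | 0.010 M | 0.040 M | 0.020 M | 0.020 M |
| reagent | 0.016 M | 0.016 M | 0.016 M | 0.0160 M |
| free catalyst | 20 µM | 20 µM | 10 µM | 20 µM |
| remark | run made earlier | run made earlier | run made earlier |  |

| run | time / min | target / % |
|---|---|---|
| summer | 4.00 | 2.8 |
| summer | 12.0 | 10.5 |
| summer | 25.0 | 14.8 |
| summer | 30.0 | 18.8 |
| summer | 50.0 | 29.4 |
| summer | 60.0 | 32.9 |
| summer | 80.0 | 42.1 |
| midnight | 12.0 | 5.3 |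
| midnight | 25.0 | 11.5 |
| midnight | 30.0 | 13.3 |
| midnight | 50.0 | 20.9 |
| midnight | 60.0 | 21.4 |
| midnight | 80.0 | 23.7 |
| winter | 6.00 | 3.0 |
| winter | 12.0 | 2.2 |
| winter | 25.0 | 5.5 |
| winter | 40.0 | 12.1 |
| winter | 80.0 | 19.5 |

(standard deviation of a reading: 1 percentage point)

- the numbers in the tables scatter with a standard deviation of 1 percentage point
- what has left substrate counts as converted, also if it is not yet product

- factor on the rate of making target when 50 % of the substrate are converted if free catalyst is charged twice over
- factor on the rate when 50 % of the substrate are converted if free catalyst is charged at 2.0 µM instead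

In the summer run target is made at 8.75 × 10⁻⁵ M min⁻¹ up to 12.0 min, then at 4.65 × 10⁻⁵ M min⁻¹ up to 80.0 min.

f = later slope / earlier slope = 0.531

This fade is a reading and carries the scatter of its points. By the knee in the summer run, target has taken 6.56 % of the reagent charge if each target takes one reagent, less than the 46.9 % lost from the slope, so treat the fade as a clock running beside the target.

Now draw this flask. Take its starting slope as the geometric mean of the summer slope and the midnight run's 1.77 × 10⁻⁴ M min⁻¹ up to 30.0 min, which gives 1.25 × 10⁻⁴ M min⁻¹. Put the knee at 12.0 min, with target at 0.00149 M. After it the slope is 6.62 × 10⁻⁵ M min⁻¹, reaching 0.00599 M at 80.0 min. That is below the 0.00948 M of the midnight run's last reading, so expect no level yet.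

Substrate is not read, so place the 50 % moment inside the knee, at fade √f. Take the moment with doubled catalyst as near the start, at fade 1, and the moment with 2.0 µM as past the knee, at fade f.

dbl ≈ 2 / √f = 2.74

ratio ≈ (2.0 µM / 20 µM) × √f = 0.0729

The forecast gave 2 and 0.1, holding “At fixed composition, reagent effects leave catalyst scaling linear”; my reckoning differs from it.

This flask gives 2.55 and 0.0858.

    substrate + free catalyst ⇌ free catalyst + open intermediate (K = 1.40, k = 110 L mol⁻¹ s⁻¹)
    free catalyst + open intermediate ⇌ catalyst intermediate (K = 16.0 L mol⁻¹, k = 3900 L mol⁻¹ s⁻¹)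
    reagent + catalyst intermediate → free catalyst + target (k = 130 L mol⁻¹ s⁻¹)
    reagent ⇌ dormant form (K = 1.60, k = 0.00210 s⁻¹)

Beyond the catalyst factor, doubling gains 1.27, less than my 1.37, and the 2.0 µM flask keeps 0.858, more than my 0.729. In this flask the forward step into dormant form alone gives reagent a half-life of 5.5 min at 4.50 min, and at 80.0 min the step making target uses reagent at 0.13 of that step's forward rate. After 8.00 min this flask holds 46.0 % of its reagent charge, with dormant form at 0.00765 M and target at 4.95 % of the substrate charged.

The runs come from a simulation with constants of no real substance, noise included.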